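Retrosynthesis: after removal of two silyl ethers, the C3–OH bond is cut (enolate oxidation), then C2–C1' (conjugate arylation of a chromone by a ring B boronic acid), then ring C (C4, C3 and C2 taken off a salicylaldehyde).
Ring A is cut at C5–C6, C6–C7, C8–C8a and C8a–C4a into a prenylated α-diazo vinyl ketone and a prenylated siloxyalkyne.
Enabling feature: ring A is a pentasubstituted resorcinol in which O7 and O1 flank the C8 prenyl group and a second prenyl sits at C6; building the ring from two acyclic pieces fixes this pattern and leaves only C4a free next to O1–H.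
Forward order: ring A (benzannulation), then ring C (formylation, alkynylation, chromone closure), then attachment of ring B and hydroxylation.
Stereochemistry: C2 comes from the chiral pyridine–oxazoline palladium catalyst in the arylation, C3 from the C2 aryl group, which steers the oxidant to the trans face.

Key step: step 5

Assumption: (R)-t-BuPyOx, (R)-4-tert-butyl-2-(pyridin-2-yl)-4,5-dihydrooxazole, is taken to give the (2S)-flavanone, by analogy with the facial sense known for cyclic enones; were the sense the opposite, the mirror-image ligand would be used.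

Step 1
Reactants: 1 5-methylhex-4-enoic acid
Product: 3 N-methoxy-N,5-dimethylhex-4-enamide, via acyl imidazole 2 (not isolated)
Conditions: CDI, CH2Cl2, rt; then MeNH(OMe)·HCl, rt
Reagents that add atoms: N,O-dimethylhydroxylamine hydrochloride, CNOC.Cl
Why: CDI activates the acid as acyl imidazole 2, which acylates the hydroxylamine at room temperature without touching the trisubstituted olefin (amide formation by acyl transfer).

Step 2
Reactants: 3 N-methoxy-N,5-dimethylhex-4-enamide; 4 vinylmagnesium bromide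
Product: 5 7-methylocta-1,6-dien-3-one
Conditions: CH2=CHMgBr, THF, 0 °C; inverse quench into cold 1 M HCl
Reagents that add atoms: none
Why: Weinreb ketone synthesis: the N-methoxy-N-methyl amide takes up only one equivalent of the Grignard reagent, and the inverse quench into cold acid protonates the released N,O-dimethylhydroxylamine before it can add to the vinyl ketone.

Step 3
Reactants: 5 7-methylocta-1,6-dien-3-one
Product: 8 4-diazo-7-methylocta-1,6-dien-3-one, via lithium dienolate 6 (not isolated), via trifluoroacetyl diketone 7 (not isolated)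
Conditions: LiN(SiMe3)2, THF, −78 °C (5 added slowly); CF3CO2CH2CF3, −78 °C; aq. HCl work-up; then MsN3, Et3N, H2O, MeCN, rt
Reagents that add atoms: methanesulfonyl azide, CS(=O)(=O)N=[N+]=[N-]
Why: Detrifluoroacetylative diazo transfer: C4 is the only enolisable position, so kinetic deprotonation gives dienolate 6, Claisen-type acylation with the activated trifluoroacetate gives diketone 7, and MsN3 then transfers the diazo group to C4 with loss of the trifluoroacetyl group rather than the acryloyl group because the former is the more electrophilic carbonyl; slow addition of 5 to the cold base keeps free enone scarce and so suppresses anionic oligomerisation.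

Step 4
Reactants: 9 ethyl 4-methylpent-3-enoate
Product: 11 triisopropyl[(5-methylhex-4-en-1-yn-1-yl)oxy]silane, via lithium ynolate 10 (not isolated)
Conditions: CH2Br2, lithium 2,2,6,6-tetramethylpiperidide, THF, −78 °C; then n-BuLi, −78 °C to rt; then i-Pr3SiCl, −78 °C to rt
Reagents that add atoms: dibromomethane, BrCBr; chlorotriisopropylsilane, CC(C)[Si](Cl)(C(C)C)C(C)C
Why: Kowalski ester homologation: LiCHBr2 adds to the ester carbonyl, bromine–lithium exchange triggers 1,2-shift of the allylic chain to give ynolate 10, and the bulky silyl chloride traps it on oxygen.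

Step 5
Reactants: 8 4-diazo-7-methylocta-1,6-dien-3-one; 11 triisopropyl[(5-methylhex-4-en-1-yn-1-yl)oxy]silane
Product: 16 2,4-bis(3-methylbut-2-en-1-yl)-3-[(triisopropylsilyl)oxy]phenol, via vinylketene 12 (not isolated), via vinylcyclobutenone 13 (not isolated), via dienylketene 14 (not isolated), via cyclohexadienone 15 (not isolated)
Conditions: hν (medium-pressure Hg lamp, Pyrex), 11 (1.5 equiv), ClCH2CH2Cl, rt; then 80 °C
Reagents that add atoms: none
Why: Direct irradiation expels N2 with 1,2-shift of the vinyl group (photochemical Wolff rearrangement) to give vinylketene 12, whose carbonyl carbon is attacked by the oxygen-remote carbon of the electron-rich alkyne 11, so that the [2+2] cycloaddition gives only the 2-prenyl-3-siloxy-4-vinylcyclobutenone 13. Ring strain then drives thermal 4π electrocyclic opening to dienylketene 14, and ring A is closed by 6π electrocyclisation (bond C8a–C4a) to dienone 15, which tautomerises to phenol 16; the four-membered ring of 13 arises by [2+2] cycloaddition and is only transient. The closest known reaction type is the Danheiser benzannulation of α-diazo ketones with siloxyalkynes to resorcinol monosilyl ethers. No stereocentre is created. The step needs regioselective ketene–alkyne union, secured by the polarisation of the ynol ether, discrimination against the three trisubstituted olefins, secured by the much greater ketenophilicity of the ynol ether, and vinyl migration ahead of 1,2-hydride shift from the neighbouring CH2, favoured by unsensitised irradiation in which loss of N2 and migration are concerted. Because of the way the six ring atoms are stitched together, the unprotected oxygen ends up as the future O1 beside the C8 side chain, the silylated one as O7 between both side chains, and C4a remains the single unsubstituted position ortho to the free phenol.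

Step 6
Reactants: 16 2,4-bis(3-methylbut-2-en-1-yl)-3-[(triisopropylsilyl)oxy]phenol
Product: 17 2-hydroxy-3,5-bis(3-methylbut-2-en-1-yl)-4-[(triisopropylsilyl)oxy]benzaldehyde
Conditions: MgCl2, Et3N, (CH2O)n, MeCN, reflux
Reagents that add atoms: paraformaldehyde (as formaldehyde), C=O
Why: Magnesium-mediated ortho-formylation of a phenol (Casnati–Skattebøl reaction) delivers the formyl group only ortho to the free hydroxyl, here at the single open position C4a, under conditions that are basic and mild enough for the silyl ether and the acid-sensitive prenyl groups.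

Step 7
Reactants: 17 2-hydroxy-3,5-bis(3-methylbut-2-en-1-yl)-4-[(triisopropylsilyl)oxy]benzaldehyde; 18 ethynylmagnesium bromide
Product: 19 1-{2-hydroxy-3,5-bis(3-methylbut-2-en-1-yl)-4-[(triisopropylsilyl)oxy]phenyl}prop-2-yn-1-ol (racemic)
Conditions: HC≡CMgBr (3 equiv), THF, 0 °C to rt; aq. NH4Cl
Reagents that add atoms: none
Why: 1,2-Addition of an alkynyl Grignard reagent to the aldehyde, the first equivalent serving to deprotonate the phenol, installs C3 and C2 of ring C as a terminal alkyne.

Step 8
Reactants: 19 1-{2-hydroxy-3,5-bis(3-methylbut-2-en-1-yl)-4-[(triisopropylsilyl)oxy]phenyl}prop-2-yn-1-ol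
Product: 22 6,8-bis(3-methylbut-2-en-1-yl)-7-[(triisopropylsilyl)oxy]-4H-chromen-4-one, via ynone 20 (not isolated), via enaminone 21 (not isolated)
Conditions: MnO2, CH2Cl2, rt; filter; then Et2NH, EtOH, rt to 60 °C
Reagents that add atoms: none
Why: MnO2 oxidises the benzylic propargylic alcohol to ynone 20, conjugate addition of Et2NH gives enaminone 21, and the phenol then closes ring C by addition–elimination at the β-carbon, a path that allows only the 6-endo product and excludes the five-membered benzofuranone (chromone synthesis from o-hydroxyaryl ynones).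

Step 9
Reactants: 23 4-bromophenol; 24 1-bromo-3-methylbut-2-ene (prenyl bromide)
Product: 25 4-bromo-2-(3-methylbut-2-en-1-yl)phenol
Conditions: NaH, toluene, 0 °C to rt
Reagents that add atoms: none
Why: ortho-C-Allylation of a sodium phenoxide in a non-polar solvent, where the tight ion pair directs the allylic bromide to the ring carbon next to oxygen and the para position is blocked by bromine.

Step 10
Reactants: 25 4-bromo-2-(3-methylbut-2-en-1-yl)phenol
Product: 26 [4-bromo-2-(3-methylbut-2-en-1-yl)phenoxy]triisopropylsilane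
Conditions: i-Pr3SiCl, imidazole, DMF, rt
Reagents that add atoms: chlorotriisopropylsilane, CC(C)[Si](Cl)(C(C)C)C(C)C
Why: Routine silylation of a phenol with a silyl chloride and imidazole; the same silyl group as on ring A is chosen so that one fluoride treatment removes both at the end.

Step 11
Reactants: 26 [4-bromo-2-(3-methylbut-2-en-1-yl)phenoxy]triisopropylsilane
Product: 29 {3-(3-methylbut-2-en-1-yl)-4-[(triisopropylsilyl)oxy]phenyl}boronic acid, via aryllithium 27 (not isolated), via lithium borate 28 (not isolated)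
Conditions: n-BuLi, THF, −78 °C; B(Oi-Pr)3, −78 °C to rt; dilute aq. HCl
Reagents that add atoms: triisopropyl borate, CC(C)OB(OC(C)C)OC(C)C; water, O
Why: Bromine–lithium exchange at −78 °C outpaces deprotonation of the doubly activated CH2, aryllithium 27 is trapped by the borate as ate complex 28, and mild aqueous acid hydrolyses it to the boronic acid (borylation of an aryllithium).

Step 12
Reactants: 22 6,8-bis(3-methylbut-2-en-1-yl)-7-[(triisopropylsilyl)oxy]-4H-chromen-4-one; 29 {3-(3-methylbut-2-en-1-yl)-4-[(triisopropylsilyl)oxy]phenyl}boronic acid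
Product: 30 (2S)-6,8-bis(3-methylbut-2-en-1-yl)-2-{3-(3-methylbut-2-en-1-yl)-4-[(triisopropylsilyl)oxy]phenyl}-7-[(triisopropylsilyl)oxy]-2,3-dihydro-4H-chromen-4-one
Conditions: Pd(OCOCF3)2 (5 mol %), (R)-t-BuPyOx (6 mol %), NH4PF6 (30 mol %), H2O (5 equiv), ClCH2CH2Cl, 60 °C
Reagents that add atoms: none
Why: Palladium-catalysed asymmetric conjugate addition of an arylboronic acid to a chromone: the arylpalladium complex of the chiral pyridine–oxazoline ligand adds its aryl group to C2 on the face left open by the tert-butyl group and water supplies the proton at C3, so that the C2 stereocentre is set as S by the catalyst, while the isolated trisubstituted olefins are too hindered to insert.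

Step 13
Reactants: 30 (2S)-6,8-bis(3-methylbut-2-en-1-yl)-2-{3-(3-methylbut-2-en-1-yl)-4-[(triisopropylsilyl)oxy]phenyl}-7-[(triisopropylsilyl)oxy]-2,3-dihydro-4H-chromen-4-one
Product: 32 (2R,3R)-3-hydroxy-6,8-bis(3-methylbut-2-en-1-yl)-2-{3-(3-methylbut-2-en-1-yl)-4-[(triisopropylsilyl)oxy]phenyl}-7-[(triisopropylsilyl)oxy]-2,3-dihydro-4H-chromen-4-one, via potassium enolate 31 (not isolated)
Conditions: KN(SiMe3)2, THF, −78 °C; then 3-phenyl-2-(phenylsulfonyl)oxaziridine, −78 °C; AcOH quench at −78 °C
Reagents that add atoms: 3-phenyl-2-(phenylsulfonyl)oxaziridine, O=S(=O)(c1ccccc1)N1OC1c1ccccc1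
Why: Enolate hydroxylation with a 2-sulfonyloxaziridine (Davis oxidation): potassium enolate 31 is formed and oxidised at −78 °C, where retro-oxa-Michael opening of ring C is slow, and the oxidant approaches C3 anti to the C2 aryl group, giving the 2,3-trans (2R,3R) product, which is also the more stable epimer; the reagent leaves isolated olefins alone at this temperature.

Step 14
Reactants: 32 (2R,3R)-3-hydroxy-6,8-bis(3-methylbut-2-en-1-yl)-2-{3-(3-methylbut-2-en-1-yl)-4-[(triisopropylsilyl)oxy]phenyl}-7-[(triisopropylsilyl)oxy]-2,3-dihydro-4H-chromen-4-one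
Product: 33 lespeflorin B3, (2R,3R)-3,7-dihydroxy-2-[4-hydroxy-3-(3-methylbut-2-en-1-yl)phenyl]-6,8-bis(3-methylbut-2-en-1-yl)-2,3-dihydro-4H-chromen-4-one
Conditions: Bu4NF, AcOH, THF, 0 °C
Reagents that add atoms: none
Why: Fluoride-induced cleavage of both aryl silyl ethers, buffered with acetic acid so that the phenoxides are protonated at once and neither C2 epimerisation through ring opening nor cyclisation of a phenol onto a prenyl group can set in (desilylation).

Compound list
1 | 5-methylhex-4-enoic acid | CC(C)=CCCC(=O)O | starting material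
2 | 1-(1H-imidazol-1-yl)-5-methylhex-4-en-1-one | CC(C)=CCCC(=O)n1ccnc1 | intermediate
3 | N-methoxy-N,5-dimethylhex-4-enamide | CC(C)=CCCC(=O)N(C)OC | intermediate
4 | vinylmagnesium bromide | C=C[Mg]Br | starting material
5 | 7-methylocta-1,6-dien-3-one | C=CC(=O)CCC=C(C)C | intermediate
6 | lithium 7-methylocta-1,3,6-trien-3-olate | [Li]OC(C=C)=CCC=C(C)C | intermediate
7 | 1,1,1-trifluoro-3-(3-methylbut-2-en-1-yl)hex-5-ene-2,4-dione (racemic) | C=CC(=O)C(CC=C(C)C)C(=O)C(F)(F)F | intermediate
8 | 4-diazo-7-methylocta-1,6-dien-3-one | C=CC(=O)C(=[N+]=[N-])CC=C(C)C | intermediate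
9 | ethyl 4-methylpent-3-enoate | CCOC(=O)CC=C(C)C | starting material
10 | lithium 5-methylhex-4-en-1-yn-1-olate | [Li]OC#CCC=C(C)C | intermediate
11 | triisopropyl[(5-methylhex-4-en-1-yn-1-yl)oxy]silane | CC(C)=CCC#CO[Si](C(C)C)(C(C)C)C(C)C | intermediate
12 | 2-ethenyl-5-methylhexa-1,4-dien-1-one | O=C=C(C=C)CC=C(C)C | intermediate
13 | 4-ethenyl-2,4-bis(3-methylbut-2-en-1-yl)-3-[(triisopropylsilyl)oxy]cyclobut-2-en-1-one (racemic) | C=CC1(CC=C(C)C)C(=O)C(CC=C(C)C)=C1O[Si](C(C)C)(C(C)C)C(C)C | intermediate
14 | (3E)-2,4-bis(3-methylbut-2-en-1-yl)-3-[(triisopropylsilyl)oxy]hexa-1,3,5-trien-1-one | O=C=C(CC=C(C)C)/C(O[Si](C(C)C)(C(C)C)C(C)C)=C(\C=C)CC=C(C)C | intermediate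
15 | 2,4-bis(3-methylbut-2-en-1-yl)-3-[(triisopropylsilyl)oxy]cyclohexa-2,4-dien-1-one | O=C1CC=C(CC=C(C)C)C(O[Si](C(C)C)(C(C)C)C(C)C)=C1CC=C(C)C | intermediate
16 | 2,4-bis(3-methylbut-2-en-1-yl)-3-[(triisopropylsilyl)oxy]phenol | CC(C)=CCc1ccc(O)c(CC=C(C)C)c1O[Si](C(C)C)(C(C)C)C(C)C | intermediate
17 | 2-hydroxy-3,5-bis(3-methylbut-2-en-1-yl)-4-[(triisopropylsilyl)oxy]benzaldehyde | O=Cc1cc(CC=C(C)C)c(O[Si](C(C)C)(C(C)C)C(C)C)c(CC=C(C)C)c1O | intermediate
18 | ethynylmagnesium bromide | C#C[Mg]Br | starting material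
19 | 1-{2-hydroxy-3,5-bis(3-methylbut-2-en-1-yl)-4-[(triisopropylsilyl)oxy]phenyl}prop-2-yn-1-ol (racemic) | C#CC(O)c1cc(CC=C(C)C)c(O[Si](C(C)C)(C(C)C)C(C)C)c(CC=C(C)C)c1O | intermediate
20 | 1-{2-hydroxy-3,5-bis(3-methylbut-2-en-1-yl)-4-[(triisopropylsilyl)oxy]phenyl}prop-2-yn-1-one | C#CC(=O)c1cc(CC=C(C)C)c(O[Si](C(C)C)(C(C)C)C(C)C)c(CC=C(C)C)c1O | intermediate
21 | (2E)-3-(diethylamino)-1-{2-hydroxy-3,5-bis(3-methylbut-2-en-1-yl)-4-[(triisopropylsilyl)oxy]phenyl}prop-2-en-1-one | CCN(CC)/C=C/C(=O)c1cc(CC=C(C)C)c(O[Si](C(C)C)(C(C)C)C(C)C)c(CC=C(C)C)c1O | intermediate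
22 | 6,8-bis(3-methylbut-2-en-1-yl)-7-[(triisopropylsilyl)oxy]-4H-chromen-4-one | O=c1ccoc2c(CC=C(C)C)c(O[Si](C(C)C)(C(C)C)C(C)C)c(CC=C(C)C)cc12 | intermediate
23 | 4-bromophenol | Oc1ccc(Br)cc1 | starting material
24 | 1-bromo-3-methylbut-2-ene (prenyl bromide) | CC(C)=CCBr | starting material
25 | 4-bromo-2-(3-methylbut-2-en-1-yl)phenol | CC(C)=CCc1cc(Br)ccc1O | intermediate
26 | [4-bromo-2-(3-methylbut-2-en-1-yl)phenoxy]triisopropylsilane | CC(C)=CCc1cc(Br)ccc1O[Si](C(C)C)(C(C)C)C(C)C | intermediate
27 | {3-(3-methylbut-2-en-1-yl)-4-[(triisopropylsilyl)oxy]phenyl}lithium | [Li]c1ccc(O[Si](C(C)C)(C(C)C)C(C)C)c(CC=C(C)C)c1 | intermediate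
28 | lithium triisopropoxy{3-(3-methylbut-2-en-1-yl)-4-[(triisopropylsilyl)oxy]phenyl}borate | [Li+].CC(C)O[B-](OC(C)C)(OC(C)C)c1ccc(O[Si](C(C)C)(C(C)C)C(C)C)c(CC=C(C)C)c1 | intermediate
29 | {3-(3-methylbut-2-en-1-yl)-4-[(triisopropylsilyl)oxy]phenyl}boronic acid | CC(C)=CCc1cc(B(O)O)ccc1O[Si](C(C)C)(C(C)C)C(C)C | intermediate
30 | (2S)-6,8-bis(3-methylbut-2-en-1-yl)-2-{3-(3-methylbut-2-en-1-yl)-4-[(triisopropylsilyl)oxy]phenyl}-7-[(triisopropylsilyl)oxy]-2,3-dihydro-4H-chromen-4-one | CC(C)=CCc1cc([C@H]2Oc3c(cc(CC=C(C)C)c(O[Si](C(C)C)(C(C)C)C(C)C)c3CC=C(C)C)C(=O)C2)ccc1O[Si](C(C)C)(C(C)C)C(C)C | intermediate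
31 | potassium (2S)-6,8-bis(3-methylbut-2-en-1-yl)-2-{3-(3-methylbut-2-en-1-yl)-4-[(triisopropylsilyl)oxy]phenyl}-7-[(triisopropylsilyl)oxy]-2H-chromen-4-olate | CC(C)=CCc1cc([C@H]2Oc3c(cc(CC=C(C)C)c(O[Si](C(C)C)(C(C)C)C(C)C)c3CC=C(C)C)C(O[K])=C2)ccc1O[Si](C(C)C)(C(C)C)C(C)C | intermediate
32 | (2R,3R)-3-hydroxy-6,8-bis(3-methylbut-2-en-1-yl)-2-{3-(3-methylbut-2-en-1-yl)-4-[(triisopropylsilyl)oxy]phenyl}-7-[(triisopropylsilyl)oxy]-2,3-dihydro-4H-chromen-4-one | CC(C)=CCc1cc([C@H]2Oc3c(cc(CC=C(C)C)c(O[Si](C(C)C)(C(C)C)C(C)C)c3CC=C(C)C)C(=O)[C@@H]2O)ccc1O[Si](C(C)C)(C(C)C)C(C)C | intermediate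
33 | lespeflorin B3, (2R,3R)-3,7-dihydroxy-2-[4-hydroxy-3-(3-methylbut-2-en-1-yl)phenyl]-6,8-bis(3-methylbut-2-en-1-yl)-2,3-dihydro-4H-chromen-4-one | CC(C)=CCc1cc([C@H]2Oc3c(cc(CC=C(C)C)c(O)c3CC=C(C)C)C(=O)[C@@H]2O)ccc1O | target

Total step count: 14. Longest linear sequence: 10 steps (steps 1, 2, 3, 5, 6, 7, 8, 12, 13, 14).

Steps most likely to fail

Step 13. The potassium enolate may open by β-elimination of the ring oxygen (retro-oxa-Michael) to a chalcone phenoxide; reclosure is not face-selective, so the C2 configuration would erode, and the hydroxylation itself may stall. The fallback sets both stereocentres by nucleophilic epoxidation of a chalcone, to which the prenyl olefins are inert, and makes step 12 unnecessary as well. It sets out from salicylaldehyde 17 and aryl bromide 26 and comes back to the route at 32. Addition of MeMgBr (THF, 0 °C) to 17 should give the methyl carbinol F1, which MnO2 (CH2Cl2) oxidises to the 2'-hydroxyacetophenone F2; chloromethyl methyl ether and i-Pr2NEt then give the methoxymethyl ether F3. Bromine–lithium exchange on 26 (n-BuLi, THF, −78 °C, through aryllithium 27) and a DMF quench give the ring B aldehyde F4. Deprotonation of F3 (LiN(SiMe3)2, THF, −78 °C) and addition to F4 give the aldol F5, which MsCl and Et3N dehydrate to the (E)-chalcone F6. Juliá–Colonna epoxidation (poly-L-leucine, urea–H2O2, DBU, THF) should give the (2R,3S)-epoxy ketone F7. Dilute HCl in MeOH at 40 °C removes the methoxymethyl group, and the freed phenol opens the epoxide at the benzylic carbon (6-endo, trans to the C3 oxygen, whose configuration the epoxide has fixed) to give 32.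

Step 5. From the s-E conformer of the α-alkyl diazo ketone the excited state may lose N2 to a free carbene that undergoes 1,2-hydride shift from the neighbouring allylic CH2 instead of Wolff migration, and the unsubstituted vinylketene may dimerise or be captured by product phenol before it meets the alkyne. The fallback generates the same vinylketene 12 without a carbene and without light, by dehydrochlorination of an acid chloride in the presence of the ynol ether; it also bypasses the diazo ketone. It sets out from prenyl bromide 24 and siloxyalkyne 11 and comes back at phenol 16. (E)-But-2-enoic acid is doubly deprotonated (LiN(i-Pr)2, 2 equiv, THF, −78 to 0 °C) and alkylated at the α-carbon with 24 to give 2-ethenyl-5-methylhex-4-enoic acid F8; (COCl)2 with catalytic DMF gives 2-ethenyl-5-methylhex-4-enoyl chloride F9. Slow addition of F9 to Et3N and 11 in toluene at 80 °C removes HCl across the acidic α-C–H bond to give 12, which should run through the same [2+2] addition, 4π opening and 6π closure (13, 14, 15) to 16.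

Step 3. While the enone is being deprotonated, dienolate already formed or the amide base may add in conjugate fashion to vinyl ketone that has not yet reacted and start anionic oligomerisation. The fallback generates the dienolate only when no enone is left. It sets out from vinyl ketone 5 and comes back at diketone 7, after which the diazo-transfer half of step 3 follows unchanged. Soft enolisation of 5 (Me3SiOTf, Et3N, CH2Cl2, 0 °C) gives the silyl dienol ether trimethyl{[(3Z)-7-methylocta-1,3,6-trien-3-yl]oxy}silane F10, which is purified by distillation; MeLi (THF, 0 °C) cleaves its O–Si bond to release dienolate 6 free of amine and of enone, and CF3CO2CH2CF3 at −78 °C converts it into 7.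

Further compounds
F1 | step 13 | 1-{2-hydroxy-3,5-bis(3-methylbut-2-en-1-yl)-4-[(triisopropylsilyl)oxy]phenyl}ethan-1-ol (racemic) | CC(O)c1cc(CC=C(C)C)c(O[Si](C(C)C)(C(C)C)C(C)C)c(CC=C(C)C)c1O
F2 | step 13 | 1-{2-hydroxy-3,5-bis(3-methylbut-2-en-1-yl)-4-[(triisopropylsilyl)oxy]phenyl}ethan-1-one | CC(=O)c1cc(CC=C(C)C)c(O[Si](C(C)C)(C(C)C)C(C)C)c(CC=C(C)C)c1O
F3 | step 13 | 1-{2-(methoxymethoxy)-3,5-bis(3-methylbut-2-en-1-yl)-4-[(triisopropylsilyl)oxy]phenyl}ethan-1-one | CC(=O)c1cc(CC=C(C)C)c(O[Si](C(C)C)(C(C)C)C(C)C)c(CC=C(C)C)c1OCOC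
F4 | step 13 | 3-(3-methylbut-2-en-1-yl)-4-[(triisopropylsilyl)oxy]benzaldehyde | CC(C)=CCc1cc(C=O)ccc1O[Si](C(C)C)(C(C)C)C(C)C
F5 | step 13 | 3-hydroxy-1-{2-(methoxymethoxy)-3,5-bis(3-methylbut-2-en-1-yl)-4-[(triisopropylsilyl)oxy]phenyl}-3-{3-(3-methylbut-2-en-1-yl)-4-[(triisopropylsilyl)oxy]phenyl}propan-1-one (racemic) | CC(C)=CCc1cc(C(O)CC(=O)c2cc(CC=C(C)C)c(O[Si](C(C)C)(C(C)C)C(C)C)c(CC=C(C)C)c2OCOC)ccc1O[Si](C(C)C)(C(C)C)C(C)C
F6 | step 13 | (2E)-1-{2-(methoxymethoxy)-3,5-bis(3-methylbut-2-en-1-yl)-4-[(triisopropylsilyl)oxy]phenyl}-3-{3-(3-methylbut-2-en-1-yl)-4-[(triisopropylsilyl)oxy]phenyl}prop-2-en-1-one | CC(C)=CCc1cc(/C=C/C(=O)c2cc(CC=C(C)C)c(O[Si](C(C)C)(C(C)C)C(C)C)c(CC=C(C)C)c2OCOC)ccc1O[Si](C(C)C)(C(C)C)C(C)C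
F7 | step 13 | {2-(methoxymethoxy)-3,5-bis(3-methylbut-2-en-1-yl)-4-[(triisopropylsilyl)oxy]phenyl}{(2R,3S)-3-{3-(3-methylbut-2-en-1-yl)-4-[(triisopropylsilyl)oxy]phenyl}oxiran-2-yl}methanone | O=C(c1cc(CC=C(C)C)c(O[Si](C(C)C)(C(C)C)C(C)C)c(CC=C(C)C)c1OCOC)[C@@H]1O[C@H]1c1ccc(O[Si](C(C)C)(C(C)C)C(C)C)c(CC=C(C)C)c1
F8 | step 5 | 2-ethenyl-5-methylhex-4-enoic acid (racemic) | C=CC(CC=C(C)C)C(=O)O
F9 | step 5 | 2-ethenyl-5-methylhex-4-enoyl chloride (racemic) | C=CC(CC=C(C)C)C(=O)Cl
F10 | step 3 | trimethyl{[(3Z)-7-methylocta-1,3,6-trien-3-yl]oxy}silane | C=C/C(O[Si](C)(C)C)=C/CC=C(C)C
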